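## Analysis of the target

Radermachol (14) is an achiral, fully unsaturated pentacycle. Benzo ring A is fused to the seven-membered ring B, ring B is fused to a furan (ring C) through furan C3 and C4, the furan is fused through C4 and C5 to the six-membered ring D, and ring D carries benzo ring E. Atom labels used below: furan O1, C2 (bearing the 2-methylprop-1-enyl group), C3, C4, C5; Cf is the ring B ketone carbon between C3 and ring A; Cc is the ring B enol carbon between ring A and the central carbon Cb; Cb sits on C4 and also carries Ch, the ring D ketone carbon bonded to ring E. There is no stereocentre, so every selectivity question is one of regio- or chemoselectivity. The sensitive groups are the enolised 1,3-diketone Cc(OH)=Cb–Ch=O (acidic, nucleophilic at oxygen, chelating) and the 2-alkenylfuran (labile to acid, electrophiles and oxidants). The difficulty is that all four furan carbons bear different substituents and must be addressed one by one, and that a seven-membered ring has to be closed between two aryl ketone carbons without the five-membered aldol and Claisen closures that two ortho acyl groups on ring A invite. The strategy rests on C5: it is an α-carbon of the furan bonded directly to a ring E carbon ortho to Ch, and because ring B occupies only C3 and C4, a precursor keeps an α C–H bond at C5 within six-membered reach of an aryl halide carried on Ch. The other α-carbon, C2, is distinguished from C5 by that very ring closure when the furan comes from symmetrical 3,4-dibromofuran (3), which is why the side chain is attached to C2 only afterwards.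

## Retrosynthetic reasoning

14 ⇒ 13. The O–CH3 bond on the ring B enol oxygen is the last bond to be cut. The free enol is the most acidic and most O-nucleophilic site; next to an ortho-haloaryl ketone under palladium and base it would close a pyranone through C–O bond formation. It therefore travels as its methyl ether 13, a vinylogous ester that a chelating boron Lewis acid can cleave at low temperature without touching the alkenylfuran.

13 ⇒ 11 + 12. The C2–alkenyl bond is cut next. Carrying the side chain from the start would require telling apart the two bromines of a 2-substituted 3,4-dibromofuran, for which the alkenyl group offers no directing element. In 11 the question does not arise: C2–H is the only furan C–H left, and it is an α C–H acidified by the Cf ketone on C3. A palladium-catalysed C–H alkenylation with alkenyl bromide 12 has to do no more than find that bond. As a gain, the acid-sensitive alkenylfuran is absent from six of the eight steps.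

11 ⇒ 10 (key disconnection). The C5–aryl bond of ring D is cut. It is a biaryl-type bond between a furan α-carbon and ring E, and in 10 the aryl bromide sits on Ch, which is attached to Cb on C4, so the two carbons are joined through a six-membered ring. Cutting ring D at Cb–Ch or Ch–aryl instead would call for acylations on a deactivated, fully substituted system. The forward reaction must arylate carbon rather than oxygen (hence the enol ether), must take C5–H rather than C2–H (secured by the tether from C4), and completes the pentacyclic skeleton.

10 ⇒ 9 ⇒ 7 + 8. The O-methyl bond and then the Cb–Ch bond are cut. Cb is the only enolisable carbon of diketone 7, flanked by the Cc ketone and the furan, so C-acylation with acid chloride 8 brings in ring E, the Ch ketone and the bromine in one step. Once ring B is closed, the Cb enolate cannot reach Cf (the closure would be bridged), so this enolate chemistry is safe.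

7 ⇒ 6. The Cb–C4 bond of ring B is cut, which leaves a methyl ketone and a furyl bromide in 6 for an intramolecular ketone α-arylation. This uses the second bromine of the symmetrical furan and forms the seven-membered ring between two sp2-rich, preorganised partners.

6 ⇒ 3 + 2 (through 4 and 5); 2 ⇒ 1. The C3–Cf bond is cut. Monolithiation of symmetrical 3 can give only one furyllithium, 4. A nitrile is chosen as the acyl acceptor because addition stops at the ketiminate 5, which gives the diaryl ketone at the right oxidation level without over-addition. The acetyl group of the ring A partner is masked as the dioxolane in 2, made from commercial 1, and is released in the same acidic work-up.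

## Alternatives that were turned down

Alternative 1: aryne insertion that expands an indanedione into ring B.
- Disconnection: the furan C3–C4 bond and the Cb–Cc bond are cut together. Ring B shrinks to an indane-1,3-dione and rings D and E become an aryne.
- Forward key step: the enolate of 2-(3-methylbut-2-enoyl)indane-1,3-dione (A1) adds to the naphthalyne released by fluoride from silyl triflate A2. The resulting aryl anion attacks a ring carbonyl, and the benzocyclobutenoxide opens by cleavage of a ring C–C(=O) bond to the ring-expanded triketone A3.
- For it: two C–C bonds and the seven-membered ring arise in one operation from two simple partners, and aryne insertion into 1,3-dicarbonyl C–C bonds is established. On convergence it is stronger than the chosen route.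
- Against it: A1 is a tricarbonyl methine, a weak and crowded nucleophile facing an aryne flanked by two methoxy groups. Three acyl groups compete in the fragmentation, so transfer of the exocyclic acyl group (no ring expansion) and O-arylation are open. After A3 the furan must still be closed from a naphthol oxygen onto the enone carbonyl, where conjugate addition to the β,β-dimethyl enone (a six-membered chromanone closure) is the easier path. The bis-demethylated intermediate is an oxidation-prone 1,4-naphthalenediol.
- Comparison: the chosen route is longer per bond formed, but each ring is closed by a reaction with a single possible regiochemical outcome, and the furan is present from the start instead of being made last beside an enone.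

Alternative 2: oxidative radical union of the diketone carbon with the furan.
- Disconnection: the Cb–C4 bond of ring D, leaving ring B to be closed afterwards at C3–Cf.
- Forward key step: Mn(OAc)3 with Cu(OAc)2 oxidises 1,3-diketone A4 to its α-radical. The radical closes a six-membered ring onto the furan β-carbon next to the aryl-bearing α-carbon, and oxidation with proton loss restores the furan and gives naphthol acid A5.
- For it: no halogen and no enol protection are needed, the ring D oxygen arrives at the right oxidation level, and the reagents are cheap. On these points it is stronger than the chosen route.
- Against it: an electrophilic diketone radical and a trivalent manganese oxidant meet an electron-rich 2-alkenyl-5-arylfuran, whose side-chain alkene and α-positions are better radical and oxidation targets than the required β-carbon, and the naphthol product is itself oxidisable. The route then ends with a seven-membered Friedel–Crafts acylation of the acid in A5 onto furan C3, under acid, next to the acid-labile alkenyl group, in competition with lactol or lactone formation with the neighbouring ketone and naphthol.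
- Comparison: the step counts are similar. The chosen route closes ring B early, under weakly basic palladium conditions and before the side chain exists, and leaves for the end a ring D closure whose regiochemistry is fixed by the tether.

Alternative 3: carbonylative oxypalladation that closes furan and ring B together.
- Disconnection: O1–C2, C3–Cf and Cf–ring A, with Cf coming from CO.
- Forward key step: under CO with a zerovalent palladium catalyst and carbonate, the aryl bromide of naphthol A6 undergoes oxidative addition and CO insertion. The naphthoxide attacks the palladium-bound alkyne, and reductive elimination joins C3 to the acyl carbon to give A7, the ring D O-methyl ether of the target.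
- For it: three bonds and two rings form in the key step and only one demethylation follows. In bond economy at the key step it is clearly stronger than the chosen route.
- Against it: A6 is a naphthalene with four different contiguous substituents, among them a free naphthol ortho to a conjugated enyne, which cyclises to a 3-unsubstituted furan as soon as base or metal is present. The productive path needs the acylpalladium unit to reach the alkyne through a medium-sized chelate, against direct carbopalladation without CO uptake and against simple hydroalkoxylation. Building A6 regioselectively would cost more steps than the whole chosen route.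
- Comparison: the chosen route gives up the three-bond key step for cheap symmetrical and ortho-disubstituted building blocks and for a key step that forms one bond at the only C–H bond within reach.

Key step: step 6

Remark on the chemistry: radermachol is an enolised triketone; it is drawn as the tautomer of the target SMILES (hydroxyl on Cc, ketone on Ch), and 9 is drawn as the corresponding ring B enol.

## Route

Step 1
Reactants: 1 2-acetylbenzonitrile
Product: 2 2-(2-methyl-1,3-dioxolan-2-yl)benzonitrile
Conditions: HOCH2CH2OH (3 equiv), TsOH·H2O (5 mol %), PhMe, reflux, Dean–Stark
Reagents that add atoms: ethane-1,2-diol, OCCO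
Why: Acid-catalysed ketalisation with azeotropic removal of water should mask the acetyl group as a dioxolane, so that only the nitrile is electrophilic toward the organolithium of step 2; the nitrile is inert to catalytic TsOH.

Step 2
Reactants: 3 3,4-dibromofuran; 2 2-(2-methyl-1,3-dioxolan-2-yl)benzonitrile
Product: 6 1-[2-(4-bromofuran-3-carbonyl)phenyl]ethan-1-one, via (4-bromofuran-3-yl)lithium 4 (not isolated), via lithium ketiminate 5 (not isolated)
Conditions: n-BuLi (1.0 equiv), Et2O, −78 °C; then 2 in THF, −78 → −20 °C; then 2 M HCl, THF, rt
Reagents that add atoms: water, O
Why: Bromine–lithium exchange on the symmetrical dibromide can give only one monolithio species, so no regiochemical question arises. Addition of the aryllithium to the nitrile stops at the ketiminate, and aqueous acid should hydrolyse the imine and the dioxolane together to the diketone.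

Step 3
Reactants: 6 1-[2-(4-bromofuran-3-carbonyl)phenyl]ethan-1-one
Product: 7 benzo[5,6]cyclohepta[1,2-c]furan-4,9(10H)-dione (tricyclic ring B diketone; CH2 = Cb between furan C4 and the Cc ketone)
Conditions: Pd2(dba)3 (2.5 mol %), Xantphos (6 mol %), K3PO4 (2.5 equiv), PhMe, 90 °C, 0.02 M
Reagents that add atoms: none
Why: Intramolecular palladium-catalysed α-arylation of a ketone: oxidative addition into the furyl C–Br bond (activated by the ortho acyl group), enolate binding and reductive elimination should close the seven-membered ring B through the Cb–C4 bond. The weak base K3PO4 keeps the free enolate concentration low, and the more acidic product cannot add to Cf because that closure would be bridged.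

Step 4
Reactants: 7 benzo[5,6]cyclohepta[1,2-c]furan-4,9(10H)-dione; 8 2-bromobenzoyl chloride
Product: 9 10-(2-bromobenzoyl)-9-hydroxy-4H-benzo[5,6]cyclohepta[1,2-c]furan-4-one (enol form of the triketone)
Conditions: MgBr2·OEt2 (2.5 equiv), i-Pr2NEt (3 equiv), 8 (1.1 equiv), CH2Cl2, 0 °C → rt; then 1 M HCl
Reagents that add atoms: none
Why: Soft enolisation of the aryl ketone and Claisen-type C-acylation of the magnesium enolate should give the 1,3-diketone, held as its magnesium chelate, rather than the enol ester. Cb is the only enolisable carbon of 7.

Step 5
Reactants: 9 10-(2-bromobenzoyl)-9-hydroxy-4H-benzo[5,6]cyclohepta[1,2-c]furan-4-one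
Product: 10 10-(2-bromobenzoyl)-9-methoxy-4H-benzo[5,6]cyclohepta[1,2-c]furan-4-one
Conditions: TMSCHN2 (2 M in hexanes, 2 equiv), PhMe/MeOH, 0 °C → rt
Reagents that add atoms: trimethylsilyldiazomethane, C[Si](C)(C)C=[N+]=[N-]
Why: O-Methylation of the acidic, hydrogen-bonded enol by a diazoalkane should give the vinylogous ester; the ring B enol ether is expected because the endocyclic double bond stays conjugated with ring A while the ortho-bromoaryl ketone is twisted. Because the chelated cis-enol is methylated, the aroyl carbon stays on the furan side of Cb, so the aryl bromide remains within reach of C5.

Step 6
Reactants: 10 10-(2-bromobenzoyl)-9-methoxy-4H-benzo[5,6]cyclohepta[1,2-c]furan-4-one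
Product: 11 2-unsubstituted radermachol methyl enol ether (pentacycle with ring D closed, furan C2–H, methyl on the ring B enol oxygen)
Conditions: Pd(OAc)2 (5 mol %), PCy3·HBF4 (10 mol %), PivOH (30 mol %), K2CO3 (2 equiv), DMA, 110 °C, 0.02 M
Reagents that add atoms: none
Why: Oxidative addition of the C–Br bond of 10 to zerovalent palladium (formed from Pd(OAc)2 and PCy3) gives a divalent arylpalladium bromide, and bromide is exchanged for pivalate. The pivalate-bound palladium cleaves the furan C5–H bond by concerted metalation–deprotonation to a seven-membered diarylpalladacycle (Pd, two ring E carbons, Ch, Cb, C4, C5), and reductive elimination forms the C5–aryl bond. The closest known reaction type is the intramolecular palladium-catalysed direct arylation of heteroarene C–H bonds by tethered aryl bromides under carbonate and pivalate. Ring D is closed as a six-membered ring by joining two sp2 carbons, the arylated carbon C5 being the ring neighbour of the tether-bearing C4, and the product is flat and conjugated, so no strain opposes closure. No stereocentre is formed. Arylation at carbon rather than oxygen is secured by the methyl ether, which leaves no nucleophilic oxygen near palladium (the free enolate would close a pyranone). C5 is taken rather than C2 because the tether starts at C4 and could reach C2 only by bridging across the furan, and the competing seven-membered closure onto the ring A C–H next to Cc involves a less reactive arene C–H bond. Intermolecular arylation of the acidic C2–H of a second molecule is suppressed by dilution.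

Step 7
Reactants: 11 2-unsubstituted radermachol methyl enol ether; 12 1-bromo-2-methylprop-1-ene
Product: 13 radermachol methyl enol ether (methyl on the ring B enol oxygen)
Conditions: Pd(OAc)2 (5 mol %), PCy3·HBF4 (10 mol %), PivOH (30 mol %), K2CO3 (2 equiv), 12 (3 equiv), DMA, 100 °C, sealed tube
Reagents that add atoms: none
Why: Palladium-catalysed direct C–H alkenylation by carboxylate-assisted metalation: C2–H is the only furan C–H left and is an α C–H acidified by the Cf ketone on C3, so oxidative addition of the alkenyl bromide, metalation at C2 and reductive elimination should attach the 2-methylprop-1-enyl group. The tetrasubstituted enol ether and the non-enolisable ketones are spectators.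

Step 8
Reactants: 13 radermachol methyl enol ether
Product: 14 radermachol
Conditions: BCl3 (1 M in CH2Cl2, 2.5 equiv), CH2Cl2, −78 → 0 °C; then aq. NaHCO3
Reagents that add atoms: none
Why: Lewis acid cleavage of a methyl ether held in a six-membered chelate with the neighbouring Ch ketone: BCl3 binds the vinylogous ester, chloride removes the methyl group, and hydrolysis of the boron enolate on work-up should give the enol. The low temperature spares the alkenylfuran.

## Compound list

1 | 2-acetylbenzonitrile | CC(=O)c1ccccc1C#N | starting material
2 | 2-(2-methyl-1,3-dioxolan-2-yl)benzonitrile | CC1(OCCO1)c1ccccc1C#N | intermediate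
3 | 3,4-dibromofuran | Brc1cocc1Br | starting material
4 | (4-bromofuran-3-yl)lithium | [Li]c1cocc1Br | intermediate
5 | lithium ketiminate: lithium (4-bromofuran-3-yl)[2-(2-methyl-1,3-dioxolan-2-yl)phenyl]methaniminide | [Li]N=C(c1cocc1Br)c1ccccc1C1(C)OCCO1 | intermediate
6 | 1-[2-(4-bromofuran-3-carbonyl)phenyl]ethan-1-one | CC(=O)c1ccccc1C(=O)c1cocc1Br | intermediate
7 | benzo[5,6]cyclohepta[1,2-c]furan-4,9(10H)-dione (ring B diketone) | O=C1Cc2cocc2C(=O)c2ccccc12 | intermediate
8 | 2-bromobenzoyl chloride | O=C(Cl)c1ccccc1Br | starting material
9 | 10-(2-bromobenzoyl)-9-hydroxy-4H-benzo[5,6]cyclohepta[1,2-c]furan-4-one (triketone, ring B enol) | O=C(c1ccccc1Br)C1=C(O)c2ccccc2C(=O)c2cocc12 | intermediate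
10 | 10-(2-bromobenzoyl)-9-methoxy-4H-benzo[5,6]cyclohepta[1,2-c]furan-4-one | COC1=C(C(=O)c2ccccc2Br)c2cocc2C(=O)c2ccccc12 | intermediate
11 | 2-unsubstituted radermachol methyl enol ether (ring D closed, furan C2–H) | COC1=C2C(=O)c3ccccc3-c3occ(C(=O)c4ccccc14)c23 | intermediate
12 | 1-bromo-2-methylprop-1-ene | CC(C)=CBr | starting material
13 | radermachol methyl enol ether (methyl on the ring B enol oxygen) | COC1=C2C(=O)c3ccccc3-c3oc(C=C(C)C)c(C(=O)c4ccccc14)c23 | intermediate
14 | radermachol | CC(C)=Cc1oc2c3c(c(O)c4ccccc4c(=O)c13)C(=O)c1ccccc1-2 | target

## Step count and least certain steps

Total: 8 steps. Longest linear sequence: 8 steps (1 → 2 → 6 → 7 → 9 → 10 → 11 → 13 → 14); counted from 3 it is 7.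

Step 6 (key step). The most likely failure is loss of bromine without ring closure, or arylation of the more acidic C2–H of a second molecule. The cause is that metalation at C5 requires the 2-bromobenzoyl group to turn into the furan plane against the puckered ring B, which slows the intramolecular C–H cleavage relative to these side paths. Fallback, from 10 back to 11: the aryl radical is generated from the same bromide with Bu3SnH (slow addition) and stoichiometric AIBN in refluxing toluene. It closes the six-membered ring onto C5 and rearomatises by loss of hydrogen, the homolytic aromatic substitution by which 2-halobenzanilides give phenanthridinones. No new compound is isolated on this path.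

Step 3. The most likely failure is intramolecular aldol addition of the methyl ketone enolate to the neighbouring diaryl ketone Cf (a five-membered closure), followed by irreversible dehydration to an indenone before palladium can capture the enolate. Fallback, from 6 back to 7: 6 is converted with TMSCl, NaI and Et3N in MeCN into its trimethylsilyl enol ether F1. F1 is then cyclised with Pd2(dba)3, P(t-Bu)3 and Bu3SnF in toluene, where a tin enolate formed by fluoride transfer is arylated and no alkali enolate or Brønsted base is present.

Step 7. The most likely failure is slow C–H cleavage at C2, which lies beside the Cf carbonyl in an electron-poor furan, so that the alkenylpalladium intermediate is reduced or the volatile bromide 12 is lost before coupling. Fallback, from 11 back to 13: 11 has no enolisable hydrogen and is metalated at C2, its most acidic C–H, with TMPZnCl·LiCl in THF to the heteroarylzinc chloride F2. F2 is coupled in the same flask with 12 under Pd(OAc)2 and SPhos (Negishi coupling).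

Step 5. The most likely failure is methylation at carbon Cb, or at the exocyclic oxygen with scrambling of the alkene geometry, because the enolate is ambident and hindered. Fallback, from 9 to 14: 9 is converted with BF3·OEt2 and i-Pr2NEt in CH2Cl2 into its difluoroboron chelate F3, a mask with no regiochemistry and no free oxygen. F3 is cyclised under the conditions of step 6 to F4, and F4 is alkenylated with 12 under the conditions of step 7 to F5. The chelate of F5 is cleaved with aqueous NaOH in MeOH/THF and mild acidification gives 14.

Step 2. The most likely failure is slow addition of the thermally fragile furyllithium 4 to the ortho-hindered nitrile, so that proton transfer to α-lithiated furans and decomposition set in on warming. Fallback, from 2 and 3 back to 6: 2 is reduced with DIBAL-H (PhMe, −78 °C, tartrate work-up) to 2-(2-methyl-1,3-dioxolan-2-yl)benzaldehyde F6. Furyllithium 4, generated as in step 2, adds to F6 at −78 °C to give the carbinol F7. MnO2 in CH2Cl2 oxidises F7 to the ketone F8, and 2 M HCl in THF removes the dioxolane to give 6.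

## Further compounds

F0 | step 6 | none | none
F1 | step 3 | (4-bromofuran-3-yl){2-[1-(trimethylsilyloxy)ethenyl]phenyl}methanone | C=C(O[Si](C)(C)C)c1ccccc1C(=O)c1cocc1Br
F2 | step 7 | C2-zincated 11 (heteroarylzinc chloride) | COC1=C2C(=O)c3ccccc3-c3oc([Zn]Cl)c(C(=O)c4ccccc14)c23
F3 | step 5 | difluoroboron chelate of triketone 9 | F[B-]1(F)OC(c2ccccc2Br)=C2c3cocc3C(=O)c3ccccc3C2=[O+]1
F4 | step 5 | ring D-closed difluoroboron chelate (furan C2–H) | F[B-]1(F)OC2=C3C(=[O+]1)c1ccccc1C(=O)c1coc(c13)-c1ccccc12
F5 | step 5 | difluoroboron chelate of radermachol | F[B-]1(F)OC2=C3C(=[O+]1)c1ccccc1C(=O)c1c(C=C(C)C)oc(c13)-c1ccccc12
F6 | step 2 | 2-(2-methyl-1,3-dioxolan-2-yl)benzaldehyde | CC1(OCCO1)c1ccccc1C=O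
F7 | step 2 | (4-bromofuran-3-yl)[2-(2-methyl-1,3-dioxolan-2-yl)phenyl]methanol | CC1(OCCO1)c1ccccc1C(O)c1cocc1Br
F8 | step 2 | (4-bromofuran-3-yl)[2-(2-methyl-1,3-dioxolan-2-yl)phenyl]methanone | CC1(OCCO1)c1ccccc1C(=O)c1cocc1Br
A1 | alternative 1 | 2-(3-methylbut-2-enoyl)indane-1,3-dione | CC(C)=CC(=O)C1C(=O)c2ccccc2C1=O
A2 | alternative 1 | 1,4-dimethoxy-3-(trimethylsilyl)naphthalen-2-yl trifluoromethanesulfonate | COc1c(OS(=O)(=O)C(F)(F)F)c([Si](C)(C)C)c(OC)c2ccccc12
A3 | alternative 1 | ring-expanded triketone (dimethoxynaphthalene-annulated benzocycloheptenedione with the 3-methylbut-2-enoyl group on the sp3 ring carbon, racemic) | CC(C)=CC(=O)C1C(=O)c2ccccc2C(=O)c2c1c(OC)c1ccccc1c2OC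
A4 | alternative 2 | 2-(3-{2-[5-(2-methylprop-1-enyl)furan-2-yl]phenyl}-3-oxopropanoyl)benzoic acid | CC(C)=Cc1ccc(o1)-c1ccccc1C(=O)CC(=O)c1ccccc1C(=O)O
A5 | alternative 2 | 2-[5-hydroxy-2-(2-methylprop-1-enyl)naphtho[1,2-b]furan-4-carbonyl]benzoic acid | CC(C)=Cc1cc2c(o1)c1ccccc1c(O)c2C(=O)c1ccccc1C(=O)O
A6 | alternative 3 | (2-bromophenyl)[4-hydroxy-1-methoxy-3-(4-methylpent-3-en-1-yn-1-yl)naphthalen-2-yl]methanone | CC(C)=CC#Cc1c(O)c2ccccc2c(OC)c1C(=O)c1ccccc1Br
A7 | alternative 3 | radermachol methyl ether with the methyl group on the ring D oxygen | CC(C)=Cc1oc2c3ccccc3c(OC)c3c2c1C(=O)c1ccccc1C3=O
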